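Atoms are numbered as in labdanes.

- **Cuts.** The C15 silyl ether and both acetates come off first. 6β-OAc traces back to a 6-ketone and 7α-OAc to an 8-en-7-one. C9–C11 is cut next (side chain as a Z-homoallyl Grignard reagent), and C1–C10 of ring A is cut last.
- **Enabling feature.** Ring B (C5–C10) carries its oxygen at C7 para to the quaternary C10–CH3, a methyl at C8 and the C8=C9 double bond. It is therefore a masked 2,4-dimethylphenol with the C4 arm on C5, and an alkenyl halide at C1 can attack C10 and dearomatise the ring.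
- **Forward order.** 4,6-Dibromo-m-xylene (ring B) gains C4 (acetone), C3–C2 (allylsilane), the C7 oxygen and C1 (Z-bromo-olefin metathesis). The palladium-catalysed dearomative cyclisation then closes ring A as the second and last ring. After that ring B is adjusted, the chain is joined at C9, and C7 and C6 are set.
- **Stereochemistry.** C10 comes from the chiral phosphine in the cyclisation. C5 comes from axial protonation in a dissolving-metal reduction (trans-decalin). C7 comes from α-face hydride followed by SN2 inversion. C6 comes from α-face hydride on the 6-ketone, whose β face is blocked by the axial methyls on C4 and C10. The 13Z geometry comes from trans-hydroalumination of but-2-yn-1-ol.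

Key step: step 6

Assumption: the (S) antipode of the P-chiral ligand is taken to give the 10β-methyl (4aR) series; if the sense of induction is the opposite, the (R) antipode is used.

## Route

Step 1
Reactants: 1 1,5-dibromo-2,4-dimethylbenzene; 2 acetone
Product: 4 2-(5-bromo-2,4-dimethylphenyl)propan-2-ol, via aryllithium 3 (not isolated)
Conditions: n-BuLi (1.0 equiv), THF, −78 °C; then acetone, −78 °C → rt; H2O
Reagents that add atoms: n-butyllithium [Li]CCCC (lithium of 3 only)
Why: Bromine–lithium exchange at one of two equivalent C–Br bonds and 1,2-addition of the aryllithium to acetone should put C4 with both methyl groups on C5; no stereocentre is formed.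

Step 2
Reactants: 4 2-(5-bromo-2,4-dimethylphenyl)propan-2-ol; 5 allyltrimethylsilane
Product: 6 1-bromo-2,4-dimethyl-5-(2-methylpent-4-en-2-yl)benzene
Conditions: Bi(OTf)3 (2 mol%), CH2Cl2, 0 °C → rt
Reagents that add atoms: none
Why: Lewis-acid ionisation of the tertiary benzylic alcohol and capture of the cumyl-type cation by the allylsilane (Hosomi–Sakurai-type SN1 allylation) should build the quaternary C4 and bring in C3, C2 and a sacrificial terminal CH2.

Step 3
Reactants: 6 1-bromo-2,4-dimethyl-5-(2-methylpent-4-en-2-yl)benzene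
Product: 7 1-methoxy-2,4-dimethyl-5-(2-methylpent-4-en-2-yl)benzene
Conditions: NaOMe, CuI (10 mol%), DMF–MeOH, 110 °C
Reagents that add atoms: sodium methoxide C[O-].[Na+]
Why: Copper-catalysed Ullmann-type methoxylation of the remaining aryl bromide should place the C7 oxygen in a form that tolerates the metathesis catalyst.

Step 4
Reactants: 7 1-methoxy-2,4-dimethyl-5-(2-methylpent-4-en-2-yl)benzene; 8 (Z)-1,2-dibromoethene
Product: 9 1-[(4Z)-5-bromo-2-methylpent-4-en-2-yl]-5-methoxy-2,4-dimethylbenzene
Conditions: Mo(NC6F5)(CHCMe2Ph)(2,5-Me2C4H2N)(O-2,6-Mes2C6H3) (5 mol%), benzene, rt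
Reagents that add atoms: none
Why: Kinetically Z-selective cross-metathesis of a terminal olefin with a 1,2-dihaloethene should exchange the terminal CH2 for CHBr (C1) and give the Z-alkenyl bromide, the only geometry from which C1 can reach C10.

Step 5
Reactants: 9 1-[(4Z)-5-bromo-2-methylpent-4-en-2-yl]-5-methoxy-2,4-dimethylbenzene
Product: 10 5-[(4Z)-5-bromo-2-methylpent-4-en-2-yl]-2,4-dimethylphenol
Conditions: BBr3, CH2Cl2, −78 → 0 °C; H2O
Reagents that add atoms: none
Why: Boron tribromide cleavage of the aryl methyl ether should free the phenol without touching the alkenyl bromide.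

Step 6
Reactants: 10 5-[(4Z)-5-bromo-2-methylpent-4-en-2-yl]-2,4-dimethylphenol
Product: 11 (4aR)-3,4a,8,8-tetramethyl-7,8-dihydronaphthalen-2(4aH)-one (labdane core: C7=O; C1=C2, C5=C6 and C8=C9 double bonds; 10β-methyl)
Conditions: [Pd(cinnamyl)Cl]2 (2.5 mol%), (S)-AntPhos (6 mol%), K2CO3, toluene, 90 °C
Reagents that add atoms: none
Why: Zerovalent palladium should insert into the Z-alkenyl C1–Br bond, the potassium phenolate should replace bromide, C-palladation at C10 (para to oxygen) should give a seven-membered palladacycle, and C(sp2)–C(sp3) reductive elimination should forge C1–C10 and leave ring B as the cross-conjugated 5,8-dien-7-one. The closest known reaction type is the palladium-catalysed enantioselective dearomative cyclisation of para-alkylphenols that carry an aryl or alkenyl halide on a meta tether. Ring A (C10–C1=C2–C3–C4–C5) closes as a six-membered ring by attack of the ring carbon next to the tether anchor, helped by the gem-dimethyl effect of C4. C10 is the only new stereocentre, and it is controlled by the bulky P-chiral monophosphine, which lets only one face of the planar phenolate approach the alkenyl ligand. The step needs attack at the methyl-bearing C10 rather than at C6–H or at oxygen. The largest phenolate coefficient lies at the para carbon, O-attack would need an eight-membered ring, and the weak base in a non-polar solvent disfavours the rearomatising C–H pathway.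

Step 7
Reactants: 11 trienone
Product: 12 labdane-core 5-en-7-one (ring A saturated; 8α-methyl; 10β-methyl)
Conditions: H2 (1 atm, two equivalents taken up), Pd/C, EtOAc, rt; then K2CO3 (cat.), MeOH, rt
Reagents that add atoms: none
Why: Heterogeneous hydrogenation should saturate the unhindered C1=C2 olefin and the C8=C9 arm (C9 bears H) but spare C5=C6, which lies between the quaternary C4 and C10; base equilibration should put the C8 methyl equatorial, a centre that step 9 erases.

Step 8
Reactants: 12 labdane-core 5-en-7-one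
Product: 15 6α-triethylsilyloxy-7-ketone (5α-H trans-decalin; 8α-methyl), via lithium enolate 13 (not isolated), via triethylsilyl enol ether 14 (not isolated)
Conditions: Li, NH3(l)–THF, t-BuOH (1 equiv), −78 °C; isoprene; NH3 off; Et3SiCl, Et3N, THF, −78 → 0 °C; crude, mCPBA, CH2Cl2–hexane, −20 °C
Reagents that add atoms: lithium [Li] (in 13 only); chlorotriethylsilane CC[Si](Cl)(CC)CC; mCPBA O=C(OO)c1cccc(Cl)c1
Why: Dissolving-metal reduction of the enone should protonate C5 axially on the α face (trans-decalin) and leave the regiodefined C6=C7 enolate, which is trapped as its silyl enol ether and oxidised from the open α face with silyl migration (Rubottom oxidation) to give the 6α-silyloxy ketone.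

Step 9
Reactants: 15 6α-triethylsilyloxy-7-ketone
Product: 17 6α-triethylsilyloxy-8-en-7-one (C9–H), via trimethylsilyl enol ether 16 (not isolated)
Conditions: Me3SiOTf, Et3N, CH2Cl2, 0 °C → rt; crude, Pd(OAc)2 (1.1 equiv), MeCN, rt
Reagents that add atoms: trimethylsilyl triflate C[Si](C)(C)OS(=O)(=O)C(F)(F)F (silyl group of 16 only)
Why: Soft enolisation should give the more substituted C7=C8 silyl enol ether, because the axial 6β-H is screened by two syn-axial methyls, and Saegusa–Ito oxidation with divalent palladium should restore the C8=C9 enone by β-hydride loss from C9.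

Step 10
Reactants: 18 but-2-yn-1-ol
Product: 19 (Z)-3-iodobut-2-en-1-ol
Conditions: NaAlH2(OCH2CH2OMe)2, THF, 0 °C → rt; then I2, −78 → 0 °C
Reagents that add atoms: iodine II
Why: Hydroxyl-directed trans-hydroalumination of the propargylic alcohol should place aluminium on the future C13 cis to CH2OH, and iodinolysis with retention should fix the geometry that becomes 13Z.

Step 11
Reactants: 19 (Z)-3-iodobut-2-en-1-ol
Product: 20 (Z)-tert-butyl[(3-iodobut-2-en-1-yl)oxy]diphenylsilane
Conditions: t-BuPh2SiCl, imidazole, DMF, rt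
Reagents that add atoms: tert-butylchlorodiphenylsilane CC(C)(C)[Si](Cl)(c1ccccc1)c1ccccc1
Why: Standard silylation should give an acid-stable ether at C15 that lasts until the final step.

Step 12
Reactants: 20 (Z)-iodoalkene silyl ether; 21 oxirane
Product: 23 (Z)-5-(tert-butyldiphenylsilyloxy)-3-methylpent-3-en-1-ol, via alkenylmagnesium chloride 22 (not isolated)
Conditions: i-PrMgCl·LiCl, THF, −20 °C → rt; then CuI (10 mol%), oxirane, −30 → 0 °C; H2O
Reagents that add atoms: isopropylmagnesium chloride CC(C)[Mg]Cl (MgCl of 22 only)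
Why: Iodine–magnesium exchange with retention of olefin geometry followed by copper-catalysed epoxide opening should add C12 and C11 without eroding the Z configuration.

Step 13
Reactants: 23 (Z)-5-(tert-butyldiphenylsilyloxy)-3-methylpent-3-en-1-ol
Product: 24 (Z)-[(5-bromo-3-methylpent-2-en-1-yl)oxy](tert-butyl)diphenylsilane
Conditions: CBr4, PPh3, CH2Cl2, 0 °C
Reagents that add atoms: carbon tetrabromide BrC(Br)(Br)Br
Why: The Appel reaction should convert the primary homoallylic alcohol into the bromide under neutral conditions.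

Step 14
Reactants: 17 6α-triethylsilyloxy-8-en-7-one; 24 (Z)-homoallylic bromide
Product: 27 6α-triethylsilyloxy-15-(tert-butyldiphenylsilyloxy)labda-8,13Z-dien-7-one, via Grignard reagent 25 (not isolated), via trimethylsilyl enol ether 26 (not isolated)
Conditions: 24, Mg, THF, rt; then CuBr·SMe2 (15 mol%), Me3SiCl, DMPU, 17, THF, −78 °C; crude, Pd(OAc)2 (1.1 equiv), MeCN, rt → 40 °C
Reagents that add atoms: magnesium [Mg] (in 25 only); chlorotrimethylsilane C[Si](C)(C)Cl (silyl group of 26 only)
Why: Copper-catalysed, chlorosilane-accelerated conjugate addition should deliver the chain to C9 axially and anti to the C10 methyl (a transient centre), and Saegusa–Ito oxidation of the trapped silyl enol ether should re-form C8=C9, now tetrasubstituted.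

Step 15
Reactants: 27 6α-triethylsilyloxy dienone
Product: 29 15-(tert-butyldiphenylsilyloxy)labda-8,13Z-diene-6α,7β-diol, via 6α-hydroxy enone 28 (not isolated)
Conditions: PPTS (cat.), MeOH, rt; then CeCl3·7H2O, NaBH4, −40 °C
Reagents that add atoms: none
Why: Mild methanolysis should remove only the triethylsilyl group, and Luche 1,2-reduction should deliver hydride axially from the open α face of the enone to give the pseudo-equatorial 7β-alcohol.

Step 16
Reactants: 29 6α,7β-diol
Product: 30 7α-acetoxy-6α-hydroxy-15-(tert-butyldiphenylsilyloxy)labda-8,13Z-diene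
Conditions: AcOH, PPh3, DIAD, toluene, 0 °C → rt
Reagents that add atoms: acetic acid CC(=O)O
Why: In the Mitsunobu reaction the accessible allylic 7β-hydroxyl should be activated in preference to the 6α-hydroxyl, which is screened by C5 and the 4α-methyl, and acetate should displace it with inversion along the axial α trajectory to give the 7α-acetate.

Step 17
Reactants: 30 7α-acetoxy-6α-alcohol
Product: 31 7α-acetoxy-15-(tert-butyldiphenylsilyloxy)labda-8,13Z-dien-6-one
Conditions: Dess–Martin periodinane, CH2Cl2, 0 °C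
Reagents that add atoms: none
Why: Dess–Martin oxidation is fast and essentially neutral, so it should give the α-acetoxy ketone without epimerisation at C7 or C5 and without moving C8=C9 into conjugation.

Step 18
Reactants: 31 7α-acetoxy-6-ketone
Product: 32 7α-acetoxy-6β-hydroxy-15-(tert-butyldiphenylsilyloxy)labda-8,13Z-diene
Conditions: NaBH4, CeCl3·7H2O, MeOH, −40 °C
Reagents that add atoms: none
Why: Hydride can reach C6 only from the α face because the β face is closed by the syn-axial methyls on C4 and C10, so the axial 6β-alcohol should form, and its trans-diaxial relation to the 7α-acetate prevents acetyl migration.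

Step 19
Reactants: 32 7α-acetoxy-6β-alcohol
Product: 33 6β,7α-diacetoxy-15-(tert-butyldiphenylsilyloxy)labda-8,13Z-diene
Conditions: Ac2O, DMAP, pyridine, 40 °C
Reagents that add atoms: acetic anhydride CC(=O)OC(C)=O
Why: DMAP-catalysed acylation under gentle heating should esterify the hindered axial 6β-hydroxyl while C15 stays masked.

Step 20
Reactants: 33 diacetate silyl ether
Product: 34 6β,7α-diacetoxylabda-8,13Z-dien-15-ol (target)
Conditions: Bu4NF, AcOH, THF, 0 °C → rt
Reagents that add atoms: none
Why: Acetic-acid-buffered fluoride desilylation should free the primary allylic alcohol without hydrolysis or migration of the two acetates.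

## Compound list

1 | 1,5-dibromo-2,4-dimethylbenzene | Cc1cc(C)c(Br)cc1Br | starting material
2 | acetone | CC(C)=O | starting material
3 | (5-bromo-2,4-dimethylphenyl)lithium | [Li]c1cc(Br)c(C)cc1C | intermediate
4 | 2-(5-bromo-2,4-dimethylphenyl)propan-2-ol | CC(C)(O)c1cc(Br)c(C)cc1C | intermediate
5 | allyltrimethylsilane | C=CC[Si](C)(C)C | starting material
6 | 1-bromo-2,4-dimethyl-5-(2-methylpent-4-en-2-yl)benzene | C=CCC(C)(C)c1cc(Br)c(C)cc1C | intermediate
7 | 1-methoxy-2,4-dimethyl-5-(2-methylpent-4-en-2-yl)benzene | C=CCC(C)(C)c1cc(OC)c(C)cc1C | intermediate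
8 | (Z)-1,2-dibromoethene | Br/C=C\Br | starting material
9 | 1-[(4Z)-5-bromo-2-methylpent-4-en-2-yl]-5-methoxy-2,4-dimethylbenzene | COc1cc(C(C)(C)C/C=C\Br)c(C)cc1C | intermediate
10 | 5-[(4Z)-5-bromo-2-methylpent-4-en-2-yl]-2,4-dimethylphenol | Oc1cc(C(C)(C)C/C=C\Br)c(C)cc1C | intermediate
11 | (4aR)-3,4a,8,8-tetramethyl-7,8-dihydronaphthalen-2(4aH)-one | O=C1C=C2C(C)(C)CC=C[C@]2(C)C=C1C | intermediate
12 | labdane-core 5-en-7-one, 8α-methyl, 10β-methyl | O=C1C=C2C(C)(C)CCC[C@]2(C)C[C@@H]1C | intermediate
13 | lithium 6-en-7-olate, 5α-H | C1=C(O[Li])[C@@H](C)C[C@@]2(C)CCCC(C)(C)[C@H]12 | intermediate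
14 | 7-triethylsilyloxy-6-ene, 5α-H | C1=C(O[Si](CC)(CC)CC)[C@@H](C)C[C@@]2(C)CCCC(C)(C)[C@H]12 | intermediate
15 | 6α-triethylsilyloxy-7-ketone, 5α-H, 8α-methyl | CC[Si](CC)(CC)O[C@H]1C(=O)[C@@H](C)C[C@@]2(C)CCCC(C)(C)[C@H]12 | intermediate
16 | 6α-triethylsilyloxy-7-trimethylsilyloxy-7-ene | CC[Si](CC)(CC)O[C@H]1C(O[Si](C)(C)C)=C(C)C[C@@]2(C)CCCC(C)(C)[C@H]12 | intermediate
17 | 6α-triethylsilyloxy-8-en-7-one (C9–H) | CC[Si](CC)(CC)O[C@H]1C(=O)C(C)=C[C@@]2(C)CCCC(C)(C)[C@H]12 | intermediate
18 | but-2-yn-1-ol | CC#CCO | starting material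
19 | (Z)-3-iodobut-2-en-1-ol | C/C(I)=C/CO | intermediate
20 | (Z)-tert-butyl[(3-iodobut-2-en-1-yl)oxy]diphenylsilane | C/C(I)=C/CO[Si](c1ccccc1)(c1ccccc1)C(C)(C)C | intermediate
21 | oxirane | C1CO1 | starting material
22 | (Z)-alkenylmagnesium chloride from 20 | C/C([Mg]Cl)=C/CO[Si](c1ccccc1)(c1ccccc1)C(C)(C)C | intermediate
23 | (Z)-5-(tert-butyldiphenylsilyloxy)-3-methylpent-3-en-1-ol | OCC/C(C)=C\CO[Si](c1ccccc1)(c1ccccc1)C(C)(C)C | intermediate
24 | (Z)-[(5-bromo-3-methylpent-2-en-1-yl)oxy](tert-butyl)diphenylsilane | BrCC/C(C)=C\CO[Si](c1ccccc1)(c1ccccc1)C(C)(C)C | intermediate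
25 | Grignard reagent from 24 | Br[Mg]CC/C(C)=C\CO[Si](c1ccccc1)(c1ccccc1)C(C)(C)C | intermediate
26 | 9α-alkylated 7-trimethylsilyloxy-7-ene, 6α-triethylsilyloxy | CC[Si](CC)(CC)O[C@H]1C(O[Si](C)(C)C)=C(C)[C@@H](CC/C(C)=C\CO[Si](c3ccccc3)(c3ccccc3)C(C)(C)C)[C@@]2(C)CCCC(C)(C)[C@H]12 | intermediate
27 | 6α-triethylsilyloxy-15-(tert-butyldiphenylsilyloxy)labda-8,13Z-dien-7-one | CC[Si](CC)(CC)O[C@H]1C(=O)C(C)=C(CC/C(C)=C\CO[Si](c3ccccc3)(c3ccccc3)C(C)(C)C)[C@@]2(C)CCCC(C)(C)[C@H]12 | intermediate
28 | 6α-hydroxy-15-(tert-butyldiphenylsilyloxy)labda-8,13Z-dien-7-one | O[C@H]1C(=O)C(C)=C(CC/C(C)=C\CO[Si](c3ccccc3)(c3ccccc3)C(C)(C)C)[C@@]2(C)CCCC(C)(C)[C@H]12 | intermediate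
29 | 15-(tert-butyldiphenylsilyloxy)labda-8,13Z-diene-6α,7β-diol | O[C@H]1[C@H](O)C(C)=C(CC/C(C)=C\CO[Si](c3ccccc3)(c3ccccc3)C(C)(C)C)[C@@]2(C)CCCC(C)(C)[C@H]12 | intermediate
30 | 7α-acetoxy-6α-hydroxy-15-(tert-butyldiphenylsilyloxy)labda-8,13Z-diene | O[C@H]1[C@@H](OC(C)=O)C(C)=C(CC/C(C)=C\CO[Si](c3ccccc3)(c3ccccc3)C(C)(C)C)[C@@]2(C)CCCC(C)(C)[C@H]12 | intermediate
31 | 7α-acetoxy-15-(tert-butyldiphenylsilyloxy)labda-8,13Z-dien-6-one | O=C1[C@@H](OC(C)=O)C(C)=C(CC/C(C)=C\CO[Si](c3ccccc3)(c3ccccc3)C(C)(C)C)[C@@]2(C)CCCC(C)(C)[C@H]12 | intermediate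
32 | 7α-acetoxy-6β-hydroxy-15-(tert-butyldiphenylsilyloxy)labda-8,13Z-diene | O[C@@H]1[C@@H](OC(C)=O)C(C)=C(CC/C(C)=C\CO[Si](c3ccccc3)(c3ccccc3)C(C)(C)C)[C@@]2(C)CCCC(C)(C)[C@H]12 | intermediate
33 | 6β,7α-diacetoxy-15-(tert-butyldiphenylsilyloxy)labda-8,13Z-diene | CC(=O)O[C@@H]1[C@@H](OC(C)=O)C(C)=C(CC/C(C)=C\CO[Si](c3ccccc3)(c3ccccc3)C(C)(C)C)[C@@]2(C)CCCC(C)(C)[C@H]12 | intermediate
34 | 6β,7α-diacetoxylabda-8,13Z-dien-15-ol | CC(=O)O[C@@H]1[C@@H](OC(C)=O)C(C)=C(CC/C(C)=C\CO)[C@@]2(C)CCCC(C)(C)[C@H]12 | target

## Step count and risks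

Total step count: 20. Longest linear sequence: 16 (steps 1–9 and 14–20); steps 10–13 build the side chain in parallel.

**Step 6.**
- What may go wrong: alkenylation may take place at C6–H with rearomatisation, or the ligand may discriminate poorly between the two faces of the phenolate.
- Start and return: the fallback sets out from 7 and comes back at 12.
- Path: hydroboration–oxidation of 7 (9-BBN, then NaOH/H2O2) gives 4-(5-methoxy-2,4-dimethylphenyl)-4-methylpentan-1-ol F1. Hot HBr/AcOH cleaves the methyl ether and converts the alcohol into 5-(5-bromo-2-methylpentan-2-yl)-2,4-dimethylphenol F2.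
- Closure and resolution: KOt-Bu in t-BuOH–THF at high dilution closes ring A by Winstein–Masamune para-alkylation of the phenolate, giving the racemic 5,8-dien-7-one F3. Chromatography on a chiral stationary phase gives the 10β-methyl enantiomer F4. Uptake of one equivalent of H2 over Pd/C, followed by base equilibration, gives 12.

**Step 14.**
- What may go wrong: the re-oxidation may stall, or elimination may run toward the C8 methyl group, because after axial delivery of the chain the remaining C9–H is pseudo-equatorial and poorly aligned.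
- Start and return: the fallback sets out from 17 and comes back at 27. It never makes C9 a lasting sp3 centre.
- Path: conjugate addition of PhSH (Et3N) gives the 9α-phenylthio ketone F5. Chlorination at sulfur-bearing C9 with NCS and loss of HCl gives the 9-phenylthio-8-en-7-one F6. Copper-catalysed addition–elimination of Grignard reagent 25 on this vinylogous thioester gives 27 directly.

**Step 16.**
- What may go wrong: the wrong hydroxyl may be activated, the allylic centre may ionise with loss of stereochemical fidelity, or elimination to the 6,8-diene may occur.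
- Start and return: the fallback sets out from 27 and comes back at 30. It replaces SN2 inversion by direct β-face reduction and regioselective orthoester opening.
- Path: LiBH(sec-Bu)3 attacks the enone from the equatorial β side to give the 6α-triethylsilyloxy-7α-alcohol F7. PPTS/MeOH gives the cis-6α,7α-diol F8.
- Orthoester stage: MeC(OMe)3 with acid catalysis gives the cyclic orthoacetate F9. Mild aqueous acid opens F9 to the axial ester, which is 30.

## Further compounds

F1 | step 6 | 4-(5-methoxy-2,4-dimethylphenyl)-4-methylpentan-1-ol | COc1cc(C(C)(C)CCCO)c(C)cc1C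
F2 | step 6 | 5-(5-bromo-2-methylpentan-2-yl)-2,4-dimethylphenol | Oc1cc(C(C)(C)CCCBr)c(C)cc1C
F3 | step 6 | racemic labdane-core 5,8-dien-7-one | O=C1C=C2C(C)(C)CCCC2(C)C=C1C
F4 | step 6 | 10β-methyl labdane-core 5,8-dien-7-one | O=C1C=C2C(C)(C)CCC[C@]2(C)C=C1C
F5 | step 14 | 9α-phenylthio-6α-triethylsilyloxy-7-ketone | CC[Si](CC)(CC)O[C@H]1C(=O)[C@@H](C)[C@@H](Sc3ccccc3)[C@@]2(C)CCCC(C)(C)[C@H]12
F6 | step 14 | 9-phenylthio-6α-triethylsilyloxy-8-en-7-one | CC[Si](CC)(CC)O[C@H]1C(=O)C(C)=C(Sc3ccccc3)[C@@]2(C)CCCC(C)(C)[C@H]12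
F7 | step 16 | 6α-triethylsilyloxy-7α-hydroxy-15-(tert-butyldiphenylsilyloxy)labda-8,13Z-diene | CC[Si](CC)(CC)O[C@H]1[C@@H](O)C(C)=C(CC/C(C)=C\CO[Si](c3ccccc3)(c3ccccc3)C(C)(C)C)[C@@]2(C)CCCC(C)(C)[C@H]12
F8 | step 16 | 15-(tert-butyldiphenylsilyloxy)labda-8,13Z-diene-6α,7α-diol | O[C@H]1[C@@H](O)C(C)=C(CC/C(C)=C\CO[Si](c3ccccc3)(c3ccccc3)C(C)(C)C)[C@@]2(C)CCCC(C)(C)[C@H]12
F9 | step 16 | 6α,7α-(1-methoxyethylidenedioxy) orthoacetate | COC1(C)O[C@H]2[C@@H](O1)C(C)=C(CC/C(C)=C\CO[Si](c4ccccc4)(c4ccccc4)C(C)(C)C)[C@@]3(C)CCCC(C)(C)[C@H]23
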